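Late in the grey run, at 80.0 min, the over-reaction product reads 0%, and its largest reading, 2%, lies within the scatter of 2 percentage points, so the rung of target loss in the grey run can be estimated but not measured. I take the loss of target as first-order in c(target), the one concentration I let set its rate, and I put c(target) over that run at half of its last reading. Then a loss as large as that reading, taken over the whole run, gives a rough rate constant of 0.0652 h⁻¹ and a leak half-life of about 10.6 h, which is an estimate from scattered readings. This leak half-life is the time in which such a first-order loss halves the target.

| flask | starting material | protic impurity | temperature | remark | time |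
|---|---|---|---|---|---|
| grey | 10 mM | 0.25 mM | 80 °C | run made earlier |  |
| zeta | 10 mM | 0.500 mM | 80 °C |  | 4.0 h |
| alpha | 10 mM | 0.500 mM | 125 °C |  | 4.0 h |
| epsilon | 10 mM | 0.500 mM | 95 °C |  | 4.0 h |
| gamma | 10 mM | 0.500 mM | 110 °C |  | 4.0 h |

grey run (percent of the starting material charged)

| time / min | target / % | isomer of the product / % | over-reaction product / % |
|---|---|---|---|
| 6.00 | 9 | 4 | 2 |
| 12.0 | 15 | 6 | 1 |
| 30.0 | 30 | 10 | 0 |
| 80.0 | 46 | 13 | 0 |

(readings scatter by 2 percentage points)

- the earlier runs do not show what temperature does; that part of a forecast is a guess
- no earlier run changes the charge of protic impurity; that part of a forecast is a guess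
- a reading or a percentage of target counts all its forms, free or not

1. the flask with the highest share of target in all that became target or isomer of the product or over-reaction product ("all alike" if they lie within 1.5 percentage points) (zeta / alpha / epsilon / gamma / all alike)
2. share of target in all that became target or isomer of the product or over-reaction product, zeta
3. share of target in all that became target or isomer of the product or over-reaction product, alpha
4. share of target in all that became target or isomer of the product or over-reaction product, epsilon
5. share of target in all that became target or isomer of the product or over-reaction product, gamma

The rungs above it I read from the sum of the three products. The first reading gives a half-time of 25.6 min, and the stretch between the last two readings gives 91.0 min, so the making of products slows down as the run goes on. A run of 4.0 h at 80 °C therefore holds 2.64 of the slower half-times but about 0.377 of a leak half-life, and I expect zeta to have largely finished making products while its target stays in place. So I commit to zeta near the share read last in the grey run, 78.0%, although what its larger charge of protic impurity does is a guess. No reading shows the hotter flasks, so I guess that heat shortens the leak half-life, expect a flask's share to hold while that half-life is long against its run, put zeta highest and leave the others unreckoned. The forecast gives zeta as highest, with 76%, 69%, 74.5% and 72% for zeta, alpha, epsilon and gamma, guessing for the hotter flasks that “side paths usually have higher activation energy”, and its zeta lies below my figure.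

The flasks give 79.0% for zeta, 11.6% for alpha, 64.4% for epsilon and 32.4% for gamma, so zeta is highest.

    starting material ⇌ target (K = 1.63, k = 12.8 h⁻¹, Ea = 97.0 kJ mol⁻¹, ΔH = −70.0 kJ mol⁻¹)
    starting material ⇌ isomer of the product (K = 2.40, k = 5.98 h⁻¹, Ea = 105 kJ mol⁻¹, ΔH = 12.0 kJ mol⁻¹)
    target → over-reaction product (k = 0.216 h⁻¹, Ea = 112 kJ mol⁻¹)
    starting material + target ⇌ idle adduct, settled at all times (K = 159 M⁻¹, ΔH = −63.0 kJ mol⁻¹)
    starting material + protic impurity → quenched substrate (k = 122 M⁻¹ h⁻¹, Ea = 89.0 kJ mol⁻¹)
    (constants at 110 °C)

Between 2.00 h and 4.00 h zeta's over-reaction product goes from 0.333% to 1.09%, while its target, all forms counted, goes from 51.6% to 58.3%. The same reckoning gives zeta a leak half-life of 101 h, longer than my estimate. The neighbouring flask, alpha's charge run at 110 °C, has gamma's recipe, and gamma's over-reaction product goes from 11.3% to 21.1% over the same stretch while its target goes from 29.6% to 25.8%. That gives gamma a leak half-life of 3.94 h, shorter than my estimate, against a run of 4.0 h, and the neighbouring flask ends with 21.1% of over-reaction product and a target share of 32.4%.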